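## The problem

The target is a flavone with six oxygens on its periphery: four are methyl ethers (C3, C7, C8, C2') and two are free phenols (C5 and C5'). It has no stereocentre, so there is nothing to control by relay; the whole difficulty is regiochemical. Ring A carries the unsymmetrical 5,7,8-pattern. Classical acylation routes confuse this with the 5,6,7-pattern, and a 5-hydroxy-7,8-dioxygenated flavone can isomerise to that pattern by acid-induced opening and reclosure of ring C (Wessely–Moser). The C5 hydroxyl lies peri to the carbonyl and must end up free while the C3 methoxy (also next to the carbonyl) and the C8 methoxy (para to it) stay methylated. The deprotection must therefore be mild and must not depend on telling one methyl ether from another. The C3 oxygen sits on the enone carbon of ring C and cannot be carried in by a simple two-carbon building block. Both aryl rings are electron-rich and will not tolerate strong oxidants or hot mineral acid. The enabling feature is ring C itself: the chain O1–C2=C3–C4(=O) bridges C8a and C4a, which are the oxygen-bearing carbon and its ortho neighbour of a phenol. Ring C therefore maps onto a 2-iodophenol (O1, C8a, C4a), carbon monoxide (C4) and an arylacetylene (C3, C2 and ring B).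

## Retrosynthesis

Target 20 to ether 19. The last cut is at the two O–alkyl bonds that mask the phenols. The C5 oxygen is carried as an isopropyl ether and the C5' oxygen as a benzyl ether. A C5 methyl ether would have to be removed in the presence of the C3 and C8 methyl ethers, which are the next ones at risk under a chelating Lewis acid. The isopropyl ether next to the carbonyl and the benzyl ether both fall to BCl3 at low temperature, where methyl ethers are inert. The forward step is one mild dealkylation with no protic acid able to trigger ring C isomerisation.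

Ether 19 to flavonol 18 to flavone 16. The C3–O bond is cut next. C3 arrives in ring C as the terminal CH of an alkyne, so its oxygen has to be added after ring closure. Epoxidation of the C2=C3 bond of 16 with dimethyldioxirane gives epoxide 17, and acid isomerises it to flavonol 18. Flavonol 18 has a single free hydroxyl, so its methylation to 19 is unambiguous. Building the C3 oxygen earlier (a chalcone and oxidative cyclisation) would give up the three-component ring closure.

Flavone 16 to iodophenol 8, alkyne 12 and carbon monoxide 13. Three bonds are cut at once: C4a–C4, C4–C3 and O1–C2. Against the neighbouring cuts (acylation of a phenol followed by diketone cyclisation, or a chalcone), this one fixes the ring A pattern by the position of one iodine atom and never passes through a 2-hydroxyacetophenone whose regiochemistry would be uncertain. The precursors are two simple arenes and a gas. The forward reaction must put CO between the aryl group and the alkyne, and it must close the six-membered ring and not the five-membered one.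

Iodophenol 8 to iodide 7 to ether 5. The C–I bond is cut. Electrophilic iodination of the free phenol would be expected para to the hydroxyl, which is the wrong carbon. The iodine is therefore placed by directed lithiation next to a methoxymethyl ether in 5 (through aryllithium 6), and the phenol is unmasked afterwards.

Ether 5 to phenol 4 to MOM ether 2 to phenol 1. The C–O bond at the ring carbon meta to both flanking ethers is cut. Iridium-catalysed borylation of 2 reaches only that carbon for steric reasons, and oxidation of boronate 3 gives phenol 4. The oxygen introduced here becomes O5 of the flavone, so it can be alkylated with isopropyl instead of methyl at no cost in steps. Compound 1 is commercial 2,3-dimethoxyphenol.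

Alkyne 12 to aldehyde 11 to salicylaldehyde 10 to phenol 9. The alkyne is cut back to an aldehyde (one-carbon homologation). The aldehyde is placed ortho to the free hydroxyl of commercial 4-(benzyloxy)phenol 9 by magnesium-mediated formylation. This fixes the 2-methoxy/5-benzyloxy relationship without having to differentiate two phenols.

## Roads not taken

Alternative 1: Ring A by cycloaddition on a sulfonylpyranone. The cut is through C4a–C5 and C8–C8a. The forward step adds the silyl ketene acetal diene A3 to the sulfone-activated C5=C6 bond of the pyranone A2. The adduct loses benzenesulfinic acid and methanol and aromatises to the 5-hydroxyflavone A1.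
- Merits: the C3 methoxy and ring B are already in A2, and the C5 hydroxyl emerges free as the only unmethylated oxygen of ring A. A1 is one hydrogenolysis from the target. The endgame is therefore shorter and cleaner than in the chosen plan, which spends three steps after ring formation.
- Weak points: A2 is a fully substituted 2-aryl-3-methoxy-4-pyranone carrying a sulfone, and making it is a synthesis in itself. A3 is a hydrolytically labile trioxygenated diene with a methoxy group on its reacting terminus, which lowers its reactivity and raises questions of geometry. The aromatisation must lose methanol and not silanol, and must not stop at a Michael adduct.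
- Comparison: the chosen plan sets against this two fragments made from commercial arenes by reactions of predictable regiochemistry, and a ring-forming step with direct precedent on 2-iodophenols and arylacetylenes.

Alternative 2: Ring B grown on a 2-ethynylchromone. The cut is through C1'–C2' and C5'–C6'. 2-Methoxyfuran A6 adds to the ethynylchromone A5, the oxygen bridge of the adduct opens, and ring B appears in A4 with its methoxy group and its free C5' hydroxyl already differentiated.
- Merits: ring B needs no protecting group and no prefunctionalised arene. On that count it is better than the chosen plan, which uses three steps and a benzyl group for the alkyne.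
- Weak points: A5 contains the complete tetramethoxychromone, so ring C must first be built by another method from a ring A precursor with the same 5,7,8-pattern. The route becomes longer and linear. The alkyne of A5 is activated only through the vinylogous carbonyl, and A6 is acid-labile and prone to conjugate addition and ring opening instead of cycloaddition. A4 still carries a C5 methyl ether that has to be removed next to the C3 and C8 methyl ethers, which is the selectivity problem the chosen plan avoids with the isopropyl group.

Alternative 3: A pyranone-masked polyketide folded into ring A. The cut is the C4a–C5 bond. Under Mg(OMe)2 the keto ester A8 is deprotonated to a dienolate running through the pyranone, and the ring carbon that becomes C4a attacks the terminal ester. This closes ring A and gives the 5,7-dihydroxy-8-methoxyflavone A7 after enolisation.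
- Merits: the oxygenation pattern of ring A is written into the chain, so there is no 5,7,8 versus 5,6,7 ambiguity. The C3 methoxy is in place and the C5 hydroxyl is born free.
- Weak points: A7 has two free hydroxyls on ring A and needs a selective methylation at C7 before debenzylation. This is feasible because the C5 hydroxyl is chelated, but it adds a step. A8 is a sensitive α-methoxy β-keto ester on a pyranone that can cyclise in other ways or suffer opening of the pyranone by methoxide, and its assembly is long.
- Comparison: it matches the chosen plan in regiochemical security of ring A and beats it in avoiding a late C3 oxidation. The chosen plan answers with convergence and with much simpler precursors.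

Key step: step 9

Remark: the target has no stereocentre. Epoxide 17 forms as a racemate (one enantiomer is drawn) and both of its stereocentres are erased in the same flask.

## Steps

Step 1
Reactants: 1 2,3-dimethoxyphenol
Product: 2 1,2-dimethoxy-3-(methoxymethoxy)benzene
Conditions: MOMCl, iPr2NEt, CH2Cl2, 0 °C to rt
Reagents that add atoms: chloromethyl methyl ether, COCCl
Why: O-alkylation of the phenol with an α-chloro ether (Williamson type); the MOM group protects the phenol, tolerates the borylation and later serves as the directing group for lithiation.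

Step 2
Reactants: 2 1,2-dimethoxy-3-(methoxymethoxy)benzene
Product: 4 3,4-dimethoxy-5-(methoxymethoxy)phenol, via arylboronate 3 (not isolated)
Conditions: [Ir(OMe)(cod)]2 (cat.), 4,4'-di-tert-butyl-2,2'-bipyridine, B2pin2, THF, 80 °C; then aq. NaOH, H2O2, 0 °C to rt
Reagents that add atoms: bis(pinacolato)diboron, CC1(C)OB(OC1(C)C)B1OC(C)(C)C(C)(C)O1 (boryl group of 3 only); hydrogen peroxide, OO (phenol oxygen of 4)
Why: Iridium-catalysed C–H borylation is sterically controlled and avoids C–H bonds ortho to a substituent, so only the hydrogen meta to both flanking ethers should react; basic peroxide then converts the C–B bond into C–OH at the same carbon (one-pot borylation–oxidation).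

Step 3
Reactants: 4 3,4-dimethoxy-5-(methoxymethoxy)phenol
Product: 5 1,2-dimethoxy-3-(methoxymethoxy)-5-(propan-2-yloxy)benzene
Conditions: 2-bromopropane, K2CO3, DMF, 60 °C
Reagents that add atoms: 2-bromopropane, CC(C)Br
Why: Williamson etherification of the only free phenol; the isopropyl ether is stable to organolithium, palladium and oxidant and is the ether later removed selectively next to the carbonyl.

Step 4
Reactants: 5 1,2-dimethoxy-3-(methoxymethoxy)-5-(propan-2-yloxy)benzene
Product: 7 2-iodo-4,5-dimethoxy-3-(methoxymethoxy)-1-(propan-2-yloxy)benzene, via aryllithium 6 (not isolated)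
Conditions: n-BuLi, TMEDA, THF, −20 to 0 °C; then I2, −78 °C to rt
Reagents that add atoms: n-butyllithium, [Li]CCCC (lithium of 6 only); iodine, II
Why: Directed ortho-metalation: the acetal oxygens of the MOM ether bind n-BuLi and, together with the isopropoxy group, direct deprotonation to the C–H between them and not to the C–H between isopropoxy and methoxy; iodine traps aryllithium 6 at that carbon.

Step 5
Reactants: 7 2-iodo-4,5-dimethoxy-3-(methoxymethoxy)-1-(propan-2-yloxy)benzene
Product: 8 2-iodo-5,6-dimethoxy-3-(propan-2-yloxy)phenol
Conditions: HCl (aq., dilute), MeOH, 40 °C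
Reagents that add atoms: none
Why: Acid-catalysed acetal exchange removes the MOM group as dimethoxymethane; methyl and isopropyl aryl ethers are stable to dilute methanolic acid, which is kept mild to spare the electron-rich aryl iodide.

Step 6
Reactants: 9 4-(benzyloxy)phenol
Product: 10 5-(benzyloxy)-2-hydroxybenzaldehyde
Conditions: MgCl2, Et3N, (CH2O)n, MeCN, reflux; then aq. HCl
Reagents that add atoms: paraformaldehyde (formaldehyde), C=O
Why: Magnesium-mediated ortho-formylation of a phenol (Casnati–Skattebøl): the magnesium phenoxide delivers formaldehyde to the carbon next to the phenol oxygen and a second formaldehyde oxidises the benzylic alkoxide to the aldehyde; the two ortho positions of 9 are equivalent.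

Step 7
Reactants: 10 5-(benzyloxy)-2-hydroxybenzaldehyde
Product: 11 5-(benzyloxy)-2-methoxybenzaldehyde
Conditions: MeI, K2CO3, DMF, rt
Reagents that add atoms: iodomethane, CI
Why: Williamson methylation of the only free phenol; the hydrogen-bonded salicylaldehyde hydroxyl is alkylated readily under carbonate conditions in DMF.

Step 8
Reactants: 11 5-(benzyloxy)-2-methoxybenzaldehyde
Product: 12 4-(benzyloxy)-2-ethynyl-1-methoxybenzene
Conditions: dimethyl (1-diazo-2-oxopropyl)phosphonate, K2CO3, MeOH, rt
Reagents that add atoms: dimethyl (1-diazo-2-oxopropyl)phosphonate, CC(=O)C(=[N+]=[N-])P(=O)(OC)OC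
Why: Ohira–Bestmann homologation (Seyferth–Gilbert type): methanolysis frees the diazomethylphosphonate anion, which adds to the non-enolisable aldehyde, loses dimethyl phosphate and then N2 with a 1,2-hydrogen shift to give the terminal alkyne.

Step 9
Reactants: 8 2-iodo-5,6-dimethoxy-3-(propan-2-yloxy)phenol; 12 4-(benzyloxy)-2-ethynyl-1-methoxybenzene; 13 carbon monoxide
Product: 16 2-[5-(benzyloxy)-2-methoxyphenyl]-7,8-dimethoxy-5-(propan-2-yloxy)-4H-chromen-4-one, via hydroxyaryl ynone 14 (not isolated), via enaminone 15 (not isolated)
Conditions: PdCl2(PPh3)2 (5 mol %), CO (20 bar), Et2NH, 120 °C, autoclave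
Reagents that add atoms: diethylamine, CCNCC (nitrogen of 15 only; expelled again on ring closure)
Why: Zerovalent palladium formed from PdCl2(PPh3)2 inserts into the C–I bond of 8, CO inserts to give an aroylpalladium iodide, the amine-deprotonated alkyne 12 is transferred to palladium and reductive elimination gives ynone 14 (carbonylative Sonogashira coupling). Diethylamine then adds to the ynone in conjugate fashion to give enaminone 15 (drawn E; either geometry can close), and the phenol oxygen attacks the amine-bearing carbon and expels diethylamine, closing ring C by 6-endo addition–elimination. The closest known reaction is the palladium-catalysed carbonylative annulation of 2-iodophenols with terminal arylacetylenes in diethylamine to give flavones. No stereocentre is formed. The step needs the flavone and not the aurone from 5-exo closure; routing the cyclisation through the enaminone secures this, because the phenol then attacks an sp2 carbon that already carries a leaving group. It also needs carbonylative and not direct coupling, which would lead to a 2-arylbenzofuran; CO pressure, the absence of copper and the ready migration of the electron-rich aryl group to CO favour insertion. The position of iodine in 8 places O1 next to the C8 methoxy, so the 5,7,8-pattern cannot be scrambled. The isopropyl, benzyl and methyl ethers are spectators.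

Step 10
Reactants: 16 2-[5-(benzyloxy)-2-methoxyphenyl]-7,8-dimethoxy-5-(propan-2-yloxy)-4H-chromen-4-one
Product: 18 2-[5-(benzyloxy)-2-methoxyphenyl]-3-hydroxy-7,8-dimethoxy-5-(propan-2-yloxy)-4H-chromen-4-one, via flavone epoxide 17 (not isolated)
Conditions: dimethyldioxirane, acetone/CH2Cl2, 0 °C to rt; then p-TsOH·H2O (cat.), CH2Cl2, rt
Reagents that add atoms: dimethyldioxirane, CC1(C)OO1
Why: Dimethyldioxirane epoxidises the C2=C3 bond of flavones under neutral conditions; acid opens epoxide 17 at C2 to an oxocarbenium ion stabilised by O1 and the aryl group, and loss of the C3 proton gives the flavonol. Both stereocentres of racemic 17 vanish in this isomerisation.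

Step 11
Reactants: 18 2-[5-(benzyloxy)-2-methoxyphenyl]-3-hydroxy-7,8-dimethoxy-5-(propan-2-yloxy)-4H-chromen-4-one
Product: 19 2-[5-(benzyloxy)-2-methoxyphenyl]-3,7,8-trimethoxy-5-(propan-2-yloxy)-4H-chromen-4-one
Conditions: MeI, K2CO3, acetone, reflux
Reagents that add atoms: iodomethane, CI
Why: Williamson methylation of the flavonol hydroxyl, the only free hydroxyl in 18.

Step 12
Reactants: 19 2-[5-(benzyloxy)-2-methoxyphenyl]-3,7,8-trimethoxy-5-(propan-2-yloxy)-4H-chromen-4-one
Product: 20 5,5'-dihydroxy-3,7,8,2'-tetramethoxyflavone
Conditions: BCl3, pentamethylbenzene, CH2Cl2, −78 to 0 °C; then MeOH, aq. NaHCO3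
Reagents that add atoms: none
Why: Lewis-acid ether cleavage: BCl3 bridges the C4 carbonyl and the C5 oxygen and releases the secondary isopropyl group through a six-membered boron chelate, and it cleaves the benzyl ether with the benzyl cation trapped by pentamethylbenzene (Friedel–Crafts). Methyl ethers should be inert at this temperature.

## Compound list

1 | 2,3-dimethoxyphenol | COc1cccc(O)c1OC | starting material
2 | 1,2-dimethoxy-3-(methoxymethoxy)benzene | COCOc1cccc(OC)c1OC | intermediate
3 | 2-[3,4-dimethoxy-5-(methoxymethoxy)phenyl]-4,4,5,5-tetramethyl-1,3,2-dioxaborolane | COCOc1cc(B2OC(C)(C)C(C)(C)O2)cc(OC)c1OC | intermediate (not isolated)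
4 | 3,4-dimethoxy-5-(methoxymethoxy)phenol | COCOc1cc(O)cc(OC)c1OC | intermediate
5 | 1,2-dimethoxy-3-(methoxymethoxy)-5-(propan-2-yloxy)benzene | COCOc1cc(OC(C)C)cc(OC)c1OC | intermediate
6 | [3,4-dimethoxy-2-(methoxymethoxy)-6-(propan-2-yloxy)phenyl]lithium | COCOc1c([Li])c(OC(C)C)cc(OC)c1OC | intermediate (not isolated)
7 | 2-iodo-4,5-dimethoxy-3-(methoxymethoxy)-1-(propan-2-yloxy)benzene | COCOc1c(I)c(OC(C)C)cc(OC)c1OC | intermediate
8 | 2-iodo-5,6-dimethoxy-3-(propan-2-yloxy)phenol | COc1cc(OC(C)C)c(I)c(O)c1OC | intermediate
9 | 4-(benzyloxy)phenol | Oc1ccc(OCc2ccccc2)cc1 | starting material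
10 | 5-(benzyloxy)-2-hydroxybenzaldehyde | O=Cc1cc(OCc2ccccc2)ccc1O | intermediate
11 | 5-(benzyloxy)-2-methoxybenzaldehyde | COc1ccc(OCc2ccccc2)cc1C=O | intermediate
12 | 4-(benzyloxy)-2-ethynyl-1-methoxybenzene | C#Cc1cc(OCc2ccccc2)ccc1OC | intermediate
13 | carbon monoxide | [C-]#[O+] | starting material
14 | 3-[5-(benzyloxy)-2-methoxyphenyl]-1-[2-hydroxy-3,4-dimethoxy-6-(propan-2-yloxy)phenyl]prop-2-yn-1-one | COc1ccc(OCc2ccccc2)cc1C#CC(=O)c1c(O)c(OC)c(OC)cc1OC(C)C | intermediate (not isolated)
15 | (2E)-3-[5-(benzyloxy)-2-methoxyphenyl]-3-(diethylamino)-1-[2-hydroxy-3,4-dimethoxy-6-(propan-2-yloxy)phenyl]prop-2-en-1-one | CCN(CC)/C(=C/C(=O)c1c(O)c(OC)c(OC)cc1OC(C)C)c1cc(OCc2ccccc2)ccc1OC | intermediate (not isolated)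
16 | 2-[5-(benzyloxy)-2-methoxyphenyl]-7,8-dimethoxy-5-(propan-2-yloxy)-4H-chromen-4-one | COc1ccc(OCc2ccccc2)cc1-c1cc(=O)c2c(OC(C)C)cc(OC)c(OC)c2o1 | intermediate
17 | rac-2-[5-(benzyloxy)-2-methoxyphenyl]-2,3-epoxy-7,8-dimethoxy-5-(propan-2-yloxy)-2,3-dihydro-4H-chromen-4-one (cis-fused oxirane, one enantiomer drawn) | COc1ccc(OCc2ccccc2)cc1[C@@]12O[C@@H]1C(=O)c1c(OC(C)C)cc(OC)c(OC)c1O2 | intermediate (not isolated)
18 | 2-[5-(benzyloxy)-2-methoxyphenyl]-3-hydroxy-7,8-dimethoxy-5-(propan-2-yloxy)-4H-chromen-4-one | COc1ccc(OCc2ccccc2)cc1-c1oc2c(OC)c(OC)cc(OC(C)C)c2c(=O)c1O | intermediate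
19 | 2-[5-(benzyloxy)-2-methoxyphenyl]-3,7,8-trimethoxy-5-(propan-2-yloxy)-4H-chromen-4-one | COc1ccc(OCc2ccccc2)cc1-c1oc2c(OC)c(OC)cc(OC(C)C)c2c(=O)c1OC | intermediate
20 | 5,5'-dihydroxy-3,7,8,2'-tetramethoxyflavone, that is 5-hydroxy-2-(5-hydroxy-2-methoxyphenyl)-3,7,8-trimethoxy-4H-chromen-4-one | COc1ccc(O)cc1-c1oc2c(OC)c(OC)cc(O)c2c(=O)c1OC | target

## Step count and risks

Total: 12 steps. Longest linear sequence: 9 steps (steps 1–5 and 9–12). The alkyne arm (steps 6–8) joins at step 9.

Step 9 (key step).
- What may go wrong: alkynyl transfer may outrun CO insertion, leading to direct coupling and cyclisation to a benzofuran. Diethylamine may capture the aroylpalladium intermediate as an amide. Oxidative addition into the electron-rich, doubly ortho-substituted iodide may be slow enough for the alkyne to oligomerise first.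
- Fallback: build the same ynone without palladium, setting out from 5 and 12 and returning at 16. Ether 5 is lithiated as in step 4 and the aryllithium 6 is quenched with DMF to give 3,4-dimethoxy-2-(methoxymethoxy)-6-(propan-2-yloxy)benzaldehyde F1. Alkyne 12, deprotonated with n-BuLi in THF at −78 °C, adds to F1 to give racemic 3-[5-(benzyloxy)-2-methoxyphenyl]-1-[3,4-dimethoxy-2-(methoxymethoxy)-6-(propan-2-yloxy)phenyl]prop-2-yn-1-ol F2. MnO2 in CH2Cl2 oxidises F2 to 3-[5-(benzyloxy)-2-methoxyphenyl]-1-[3,4-dimethoxy-2-(methoxymethoxy)-6-(propan-2-yloxy)phenyl]prop-2-yn-1-one F3. Dilute HCl in MeOH removes the MOM group to give ynone 14, and diethylamine in ethanol closes ring C through enaminone 15 to give 16.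

Step 4.
- What may go wrong: lithiation at the other open ring carbon (between isopropoxy and methoxy), or incomplete metalation, because the MOM group outranks a methoxy group as director only moderately.
- Fallback: use the strongest oxygen director, setting out from 5 and returning at 8. The MOM group of 5 is removed with dilute HCl in MeOH to give 2,3-dimethoxy-5-(propan-2-yloxy)phenol F4. NaH and ClC(O)NEt2 in THF convert F4 into 2,3-dimethoxy-5-(propan-2-yloxy)phenyl diethylcarbamate F5. The only hydrogen ortho to the carbamate of F5 is the desired one; s-BuLi and TMEDA at −78 °C followed by I2 give 2-iodo-5,6-dimethoxy-3-(propan-2-yloxy)phenyl diethylcarbamate F6. Hydrolysis with NaOH in ethanol at reflux gives 8.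

Step 10.
- What may go wrong: epoxidation of the electron-poor enone is slow, so the excess oxidant and long contact it needs may oxidise the dialkoxy ring B or the benzylic position.
- Fallback: replace oxidation of the alkene by deprotonation, setting out from 16 and returning at 18. Flavone 16 is treated with LiN(iPr)2 in the presence of B(OiPr)3 in THF at −78 °C, which traps the C3 anion as bis(propan-2-yl) {2-[5-(benzyloxy)-2-methoxyphenyl]-7,8-dimethoxy-4-oxo-5-(propan-2-yloxy)-4H-chromen-3-yl}boronate F7. Oxidation of F7 with H2O2 in acetic acid gives 18.

Step 12.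
- What may go wrong: chelation-assisted loss of a methyl group at C8 or C3 if the mixture is warmed too far, or benzylation of ring A if trapping of the benzyl cation is incomplete.
- Fallback: separate the two deprotections by mechanism, setting out from 19 and returning at 20. Hydrogenolysis (H2, Pd/C, ethyl acetate) removes the benzyl group to give 2-(5-hydroxy-2-methoxyphenyl)-3,7,8-trimethoxy-5-(propan-2-yloxy)-4H-chromen-4-one F8. One equivalent of BCl3 in CH2Cl2 at −78 °C then cleaves only the chelated isopropyl ether of F8 to give 20.

## Further compounds

F1 | step 9 | 3,4-dimethoxy-2-(methoxymethoxy)-6-(propan-2-yloxy)benzaldehyde | COCOc1c(C=O)c(OC(C)C)cc(OC)c1OC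
F2 | step 9 | rac-3-[5-(benzyloxy)-2-methoxyphenyl]-1-[3,4-dimethoxy-2-(methoxymethoxy)-6-(propan-2-yloxy)phenyl]prop-2-yn-1-ol | COCOc1c(C(O)C#Cc2cc(OCc3ccccc3)ccc2OC)c(OC(C)C)cc(OC)c1OC
F3 | step 9 | 3-[5-(benzyloxy)-2-methoxyphenyl]-1-[3,4-dimethoxy-2-(methoxymethoxy)-6-(propan-2-yloxy)phenyl]prop-2-yn-1-one | COCOc1c(C(=O)C#Cc2cc(OCc3ccccc3)ccc2OC)c(OC(C)C)cc(OC)c1OC
F4 | step 4 | 2,3-dimethoxy-5-(propan-2-yloxy)phenol | COc1cc(OC(C)C)cc(O)c1OC
F5 | step 4 | 2,3-dimethoxy-5-(propan-2-yloxy)phenyl diethylcarbamate | CCN(CC)C(=O)Oc1cc(OC(C)C)cc(OC)c1OC
F6 | step 4 | 2-iodo-5,6-dimethoxy-3-(propan-2-yloxy)phenyl diethylcarbamate | CCN(CC)C(=O)Oc1c(I)c(OC(C)C)cc(OC)c1OC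
F7 | step 10 | bis(propan-2-yl) {2-[5-(benzyloxy)-2-methoxyphenyl]-7,8-dimethoxy-4-oxo-5-(propan-2-yloxy)-4H-chromen-3-yl}boronate | CC(C)OB(OC(C)C)c1c(-c2cc(OCc3ccccc3)ccc2OC)oc2c(OC)c(OC)cc(OC(C)C)c2c1=O
F8 | step 12 | 2-(5-hydroxy-2-methoxyphenyl)-3,7,8-trimethoxy-5-(propan-2-yloxy)-4H-chromen-4-one | COc1ccc(O)cc1-c1oc2c(OC)c(OC)cc(OC(C)C)c2c(=O)c1OC
A1 | alternative 1 | 2-[5-(benzyloxy)-2-methoxyphenyl]-5-hydroxy-3,7,8-trimethoxy-4H-chromen-4-one | COc1ccc(OCc2ccccc2)cc1-c1oc2c(OC)c(OC)cc(O)c2c(=O)c1OC
A2 | alternative 1 | 5-(benzenesulfonyl)-2-[5-(benzyloxy)-2-methoxyphenyl]-3-methoxy-4H-pyran-4-one | COc1ccc(OCc2ccccc2)cc1-c1occ(S(=O)(=O)c2ccccc2)c(=O)c1OC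
A3 | alternative 1 | trimethyl[(1,3,4-trimethoxybuta-1,3-dien-1-yl)oxy]silane | COC=C(OC)C=C(OC)O[Si](C)(C)C
A4 | alternative 2 | 2-(5-hydroxy-2-methoxyphenyl)-3,5,7,8-tetramethoxy-4H-chromen-4-one | COc1ccc(O)cc1-c1oc2c(OC)c(OC)cc(OC)c2c(=O)c1OC
A5 | alternative 2 | 2-ethynyl-3,5,7,8-tetramethoxy-4H-chromen-4-one | C#Cc1oc2c(OC)c(OC)cc(OC)c2c(=O)c1OC
A6 | alternative 2 | 2-methoxyfuran | COc1ccco1
A7 | alternative 3 | 2-[5-(benzyloxy)-2-methoxyphenyl]-5,7-dihydroxy-3,8-dimethoxy-4H-chromen-4-one | COc1ccc(OCc2ccccc2)cc1-c1oc2c(OC)c(O)cc(O)c2c(=O)c1OC
A8 | alternative 3 | rac-methyl 4-{6-[5-(benzyloxy)-2-methoxyphenyl]-5-methoxy-4-oxo-4H-pyran-2-yl}-4-methoxy-3-oxobutanoate | COc1ccc(OCc2ccccc2)cc1-c1oc(C(OC)C(=O)CC(=O)OC)cc(=O)c1OC
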